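**Strategy**

The route rests on cutting the C7–C8 bond of the ten-membered carbocycle. With the α-methylene lactone ring (O–C6–C7–C11(=C13)–C12) the carbinol C8 forms a homoallylic alcohol, C8(O)–C7–C11=C13, the retron of a carbonyl allylation. A chromium-mediated Nozaki–Hiyama–Kishi allylation of a C8 aldehyde by the allylmetal made from a 3-(bromomethyl)butenolide therefore closes the ten-membered ring, shifts the butenolide olefin into the exocyclic methylene and sets C7 and C8 in one operation. The precursor is a nerol-derived acyclic chain with the C6 butenolide at one end and a Sharpless-derived β,γ-epoxy aldehyde at the other; C8 is then inverted while the isobutyrate is installed.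

Key step: step 14

Remark: germacranolide numbering is used throughout (carbocycle C1–C10; lactone O on C6, C7–C11(=C13H2)–C12(=O); C14 = CH2O carbon on C10; C15 = methyl on C4); TBS = tert-butyldimethylsilyl, TBDPS = tert-butyldiphenylsilyl.

**Route**

Step 1
Reactants: 1 neryl acetate
Product: 3 (2Z)-3-methyl-6-oxohex-2-en-1-yl acetate, via secondary ozonide 2 (not isolated)
Conditions: O3 (1 equiv), pyridine (cat.), CH2Cl2, −78 °C; then Me2S, −78 °C to rt
Reagents that add atoms: ozone, [O-][O+]=O
Why: Chemoselective ozonolysis, in which ozone attacks the electron-rich terminal trisubstituted olefin much faster than the olefin deactivated by the allylic acetate, so that the Z olefin of nerol survives and becomes C4=C5 while the new aldehyde carbon is C1.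

Step 2
Reactants: 4 methyl 2-[bis(2,2,2-trifluoroethoxy)phosphoryl]acetate; 5 (2-bromoethoxy)(tert-butyl)dimethylsilane
Product: 6 methyl 2-[bis(2,2,2-trifluoroethoxy)phosphoryl]-4-(TBS-oxy)butanoate (racemic)
Conditions: NaH, NaI (cat.), DMF, 0 to 60 °C
Reagents that add atoms: none
Why: C-Alkylation of the stabilised phosphonoacetate anion with a primary bromide under iodide catalysis brings in C9 and C8, and the racemic α-centre is destroyed in step 3.

Step 3
Reactants: 3 (2Z)-3-methyl-6-oxohex-2-en-1-yl acetate; 6 phosphonate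
Product: 7 methyl (2Z,6Z)-8-acetoxy-2-[2-(TBS-oxy)ethyl]-6-methylocta-2,6-dienoate
Conditions: KN(SiMe3)2, 18-crown-6, THF, −78 °C
Reagents that add atoms: none
Why: Still–Gennari variant of the Horner–Wadsworth–Emmons olefination, in which the electron-poor bis(trifluoroethyl) phosphonate eliminates rapidly from the kinetic adduct and should give the Z enoate with the ester carbon C14 cis to C2, the geometry that later places C2 and C9 trans on the oxirane.

Step 4
Reactants: 7 Z,Z-enoate acetate
Product: 8 methyl (2Z,6Z)-2-[2-(TBS-oxy)ethyl]-8-hydroxy-6-methylocta-2,6-dienoate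
Conditions: K2CO3 (cat.), MeOH, 0 °C
Reagents that add atoms: none
Why: Base-catalysed methanolysis removes the allylic acetate, while transesterification of the methyl ester is degenerate and the silyl ether is inert.

Step 5
Reactants: 8 allylic alcohol
Product: 9 methyl (2Z,6Z)-2-[2-(TBS-oxy)ethyl]-6-methyl-8-oxoocta-2,6-dienoate
Conditions: MnO2, CH2Cl2, rt
Reagents that add atoms: none
Why: MnO2 oxidises only the allylic alcohol under neutral conditions, which is the standard way to reach nerol-type Z enals without Z to E isomerisation.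

Step 6
Reactants: 9 Z-enal
Product: 10 methyl (2Z,6Z,8S)-2-[2-(TBS-oxy)ethyl]-8-hydroxy-6-methyldeca-2,6,9-trienoate
Conditions: divinylzinc (from vinylmagnesium bromide and ZnCl2, salts precipitated with 1,4-dioxane), (2S)-3-exo-morpholinoisoborneol [(−)-MIB] (10 mol %), toluene, −20 to 0 °C; aq NH4Cl
Reagents that add atoms: vinylmagnesium bromide, C=C[Mg]Br (vinyl donor, used as divinylzinc made in the flask)
Why: Amino-alcohol-catalysed 1,2-addition of an alkenylzinc reagent to an aldehyde, in which the (−)-MIB-derived catalyst should deliver the vinyl group to the Si face of the enal and set C6 as S (the spatial arrangement that is 6R in the lactone, where the CIP ranks change), the enoate being inert to organozinc.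

Step 7
Reactants: 10 hydroxy ester
Product: 11 (2Z,6Z,8S)-2-[2-(TBS-oxy)ethyl]-6-methyldeca-2,6,9-triene-1,8-diol
Conditions: iBu2AlH (4 equiv), CH2Cl2, −78 °C; aq potassium sodium tartrate
Reagents that add atoms: none
Why: 1,2-Reduction of the conjugated methyl ester by iBu2AlH gives the primary allylic alcohol at C14 with retention of the Z geometry and without touching olefins or the silyl ether.

Step 8
Reactants: 11 diol
Product: 12 (3S,4Z)-7-[(2R,3S)-3-[2-(TBS-oxy)ethyl]-3-(hydroxymethyl)oxiran-2-yl]-5-methylhepta-1,4-dien-3-ol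
Conditions: Ti(OiPr)4 (10 mol %), diethyl L-(+)-tartrate (12 mol %), tBuOOH (1.2 equiv), 4 Å MS, CH2Cl2, −25 °C
Reagents that add atoms: tert-butyl hydroperoxide, CC(C)(C)OO
Why: Sharpless asymmetric epoxidation, in which the L-(+)-tartrate catalyst should deliver oxygen to the face of C1=C10 that gives (1R,10S) with C2 and C9 trans, and the primary allylic alcohol should react far faster than the secondary C6 carbinol, whose vinyl and Z-trisubstituted olefins are poor substrates.

Step 9
Reactants: 12 epoxy diol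
Product: 13 (3S,4Z)-7-[(2R,3S)-3-[2-(TBS-oxy)ethyl]-3-(TBDPS-oxymethyl)oxiran-2-yl]-5-methylhepta-1,4-dien-3-ol
Conditions: tBuPh2SiCl (1.05 equiv), imidazole, CH2Cl2, 0 °C
Reagents that add atoms: tert-butyl(chloro)diphenylsilane, CC(C)(C)[Si](Cl)(c1ccccc1)c1ccccc1
Why: Silylation with a bulky chlorosilane is selective for the primary C14 hydroxyl over the secondary, doubly allylic C6 hydroxyl.

Step 10
Reactants: 13 secondary alcohol; 14 2-(bromomethyl)prop-2-enoic acid
Product: 15 (3S,4Z)-7-[(2R,3S)-3-[2-(TBS-oxy)ethyl]-3-(TBDPS-oxymethyl)oxiran-2-yl]-5-methylhepta-1,4-dien-3-yl 2-(bromomethyl)prop-2-enoate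
Conditions: DCC, DMAP (5 mol %), CH2Cl2, 0 °C
Reagents that add atoms: none
Why: Steglich esterification acylates the C6 hydroxyl with retention and brings in C11, C12 and C13 together with the allylic bromide.

Step 11
Reactants: 15 dienyl 2-(bromomethyl)acrylate
Product: 16 (5R)-3-(bromomethyl)-5-[(1Z)-4-[(2R,3S)-3-[2-(TBS-oxy)ethyl]-3-(TBDPS-oxymethyl)oxiran-2-yl]-2-methylbut-1-en-1-yl]furan-2(5H)-one
Conditions: second-generation Grubbs catalyst (H2IMes)(PCy3)Cl2Ru=CHPh (5–10 mol %), CH2Cl2 (5 mM), 40 °C
Reagents that add atoms: none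
Why: Ring-closing metathesis, in which the ruthenium carbene loads on the monosubstituted vinyl group and closes the five-membered lactone onto the acrylate olefin with loss of ethylene, the trisubstituted C4=C5 olefin and the C6 centre being spectators.

Step 12
Reactants: 16 bromomethyl butenolide
Product: 17 (5R)-3-(bromomethyl)-5-[(1Z)-4-[(2R,3S)-3-(2-hydroxyethyl)-3-(TBDPS-oxymethyl)oxiran-2-yl]-2-methylbut-1-en-1-yl]furan-2(5H)-one
Conditions: HF·pyridine, pyridine, THF, 0 °C
Reagents that add atoms: none
Why: Buffered HF·pyridine cleaves the unhindered primary TBS ether much faster than the neopentyl-type TBDPS ether and is neither basic nor nucleophilic enough to harm the epoxide, bromide or butenolide.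

Step 13
Reactants: 17 primary alcohol
Product: 18 (5R)-3-(bromomethyl)-5-[(1Z)-4-[(2R,3S)-3-(2-oxoethyl)-3-(TBDPS-oxymethyl)oxiran-2-yl]-2-methylbut-1-en-1-yl]furan-2(5H)-one
Conditions: Dess–Martin periodinane, NaHCO3, CH2Cl2, 0 °C to rt; used crude at once
Reagents that add atoms: none
Why: Dess–Martin oxidation under bicarbonate buffering gives the β,γ-epoxy aldehyde without a base that could trigger β-elimination of the oxirane or epimerise C6.

Step 14
Reactants: 18 epoxy aldehyde with 3-(bromomethyl)butenolide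
Product: 20 (1R,6R,7R,8S,10S)-14-(TBDPS-oxy)-1,10-epoxy-8-hydroxygermacra-4Z,11(13)-dien-12,6-olide, via allylchromium dichloride 19 (not isolated)
Conditions: CrCl2 (10 equiv), THF (2 mM), rt, slow addition of 18; aq NH4Cl
Reagents that add atoms: none
Why: Two equivalents of CrCl2 reduce the allylic bromide to the allylchromium dichloride 19 (trivalent chromium), which adds through its γ-carbon C7 to the aldehyde C8 in a six-membered Zimmerman–Traxler transition state, so that the butenolide C7=C11 olefin moves to the exocyclic C11=C13 position. The closest known reaction type is the Nozaki–Hiyama–Kishi (Barbier) allylation of aldehydes by 3-(bromomethyl)butenolides and 2-(bromomethyl)acrylates, including its intramolecular use for medium and large rings. The ten-membered carbocycle is closed in a 10-exo-trig mode with respect to the aldehyde. C7 is controlled by the C6 stereocentre, because C8 should be delivered to the butenolide face opposite the C5 substituent, which also keeps the C5–C6–C7–C8 torsion near 150° as a ten-membered ring prefers, and this gives the trans-fused lactone (7R). C8 is controlled by the chair in which the C9 tether is pseudo-equatorial (anti to C11), so that the new ring is fused diequatorially to the chair, and this should give the 8S (8α) alcohol, the C8 epimer of the ester configuration, which step 15 corrects. The step needs γ- over α-attack (inherent in the cyclic transition state), ring closure over oligomerisation (high dilution, slow addition) and tolerance of epoxide, lactone and silyl ether, which the mild, non-basic organochromium reagent provides.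

Step 15
Reactants: 20 macrocyclic 8S alcohol
Product: 21 (1R,6R,7R,8R,10S)-14-(TBDPS-oxy)-1,10-epoxy-8-(2-methylpropanoyloxy)germacra-4Z,11(13)-dien-12,6-olide
Conditions: PPh3, DIAD, isobutyric acid, toluene, 0 °C to rt
Reagents that add atoms: isobutyric acid, CC(C)C(=O)O
Why: Mitsunobu esterification, in which the alkoxyphosphonium ion at C8 is displaced by isobutyrate in an SN2 reaction with inversion, installs the ester and converts 8S into the required 8R in one operation.

Step 16
Reactants: 21 silyl-protected ester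
Product: 22 target, (1R,6R,7R,8R,10S)-1,10-epoxy-14-hydroxy-8-(2-methylpropanoyloxy)germacra-4Z,11(13)-dien-12,6-olide
Conditions: HF·pyridine, pyridine, THF, 0 °C to rt
Reagents that add atoms: none
Why: Fluoride cleaves the primary silyl ether under mildly acidic conditions, which avoids Payne rearrangement of the 2,3-epoxy alcohol, acyl migration and opening of the lactone or isobutyrate.

**Compound list**

1 | neryl acetate, (2Z)-3,7-dimethylocta-2,6-dien-1-yl acetate | CC(=O)OC/C=C(/C)CCC=C(C)C | starting material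
2 | secondary ozonide, (2Z)-5-(5,5-dimethyl-1,2,4-trioxolan-3-yl)-3-methylpent-2-en-1-yl acetate | CC(=O)OC/C=C(/C)CCC1OOC(C)(C)O1 | intermediate (not isolated)
3 | (2Z)-3-methyl-6-oxohex-2-en-1-yl acetate | CC(=O)OC/C=C(/C)CCC=O | intermediate
4 | methyl 2-[bis(2,2,2-trifluoroethoxy)phosphoryl]acetate | COC(=O)CP(=O)(OCC(F)(F)F)OCC(F)(F)F | starting material
5 | (2-bromoethoxy)(tert-butyl)dimethylsilane | CC(C)(C)[Si](C)(C)OCCBr | starting material
6 | methyl 2-[bis(2,2,2-trifluoroethoxy)phosphoryl]-4-(TBS-oxy)butanoate, racemic | COC(=O)C(CCO[Si](C)(C)C(C)(C)C)P(=O)(OCC(F)(F)F)OCC(F)(F)F | intermediate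
7 | methyl (2Z,6Z)-8-acetoxy-2-[2-(TBS-oxy)ethyl]-6-methylocta-2,6-dienoate | COC(=O)/C(CCO[Si](C)(C)C(C)(C)C)=C\CC/C(C)=C\COC(C)=O | intermediate
8 | methyl (2Z,6Z)-2-[2-(TBS-oxy)ethyl]-8-hydroxy-6-methylocta-2,6-dienoate | COC(=O)/C(CCO[Si](C)(C)C(C)(C)C)=C\CC/C(C)=C\CO | intermediate
9 | methyl (2Z,6Z)-2-[2-(TBS-oxy)ethyl]-6-methyl-8-oxoocta-2,6-dienoate | COC(=O)/C(CCO[Si](C)(C)C(C)(C)C)=C\CC/C(C)=C\C=O | intermediate
10 | methyl (2Z,6Z,8S)-2-[2-(TBS-oxy)ethyl]-8-hydroxy-6-methyldeca-2,6,9-trienoate | COC(=O)/C(CCO[Si](C)(C)C(C)(C)C)=C\CC/C(C)=C\[C@@H](O)C=C | intermediate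
11 | (2Z,6Z,8S)-2-[2-(TBS-oxy)ethyl]-6-methyldeca-2,6,9-triene-1,8-diol | OC/C(CCO[Si](C)(C)C(C)(C)C)=C\CC/C(C)=C\[C@@H](O)C=C | intermediate
12 | (3S,4Z)-7-[(2R,3S)-3-[2-(TBS-oxy)ethyl]-3-(hydroxymethyl)oxiran-2-yl]-5-methylhepta-1,4-dien-3-ol | OC[C@]1(CCO[Si](C)(C)C(C)(C)C)O[C@@H]1CC/C(C)=C\[C@@H](O)C=C | intermediate
13 | (3S,4Z)-7-[(2R,3S)-3-[2-(TBS-oxy)ethyl]-3-(TBDPS-oxymethyl)oxiran-2-yl]-5-methylhepta-1,4-dien-3-ol | CC(C)(C)[Si](c1ccccc1)(c1ccccc1)OC[C@]1(CCO[Si](C)(C)C(C)(C)C)O[C@@H]1CC/C(C)=C\[C@@H](O)C=C | intermediate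
14 | 2-(bromomethyl)prop-2-enoic acid | C=C(CBr)C(=O)O | starting material
15 | 2-(bromomethyl)acrylate of 13 (C6 S) | CC(C)(C)[Si](c1ccccc1)(c1ccccc1)OC[C@]1(CCO[Si](C)(C)C(C)(C)C)O[C@@H]1CC/C(C)=C\[C@@H](OC(=O)C(=C)CBr)C=C | intermediate
16 | (5R)-3-(bromomethyl)-5-[(1Z)-4-[(2R,3S)-3-[2-(TBS-oxy)ethyl]-3-(TBDPS-oxymethyl)oxiran-2-yl]-2-methylbut-1-en-1-yl]furan-2(5H)-one | CC(C)(C)[Si](c1ccccc1)(c1ccccc1)OC[C@]1(CCO[Si](C)(C)C(C)(C)C)O[C@@H]1CC/C(C)=C\[C@H]2OC(=O)C(CBr)=C2 | intermediate
17 | same butenolide with a 2-hydroxyethyl group on the oxirane (C8 alcohol) | CC(C)(C)[Si](c1ccccc1)(c1ccccc1)OC[C@]1(CCO)O[C@@H]1CC/C(C)=C\[C@H]2OC(=O)C(CBr)=C2 | intermediate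
18 | same butenolide with a 2-oxoethyl group on the oxirane (C8 aldehyde) | CC(C)(C)[Si](c1ccccc1)(c1ccccc1)OC[C@]1(CC=O)O[C@@H]1CC/C(C)=C\[C@H]2OC(=O)C(CBr)=C2 | intermediate
19 | allylchromium dichloride derived from 18 (CH2CrCl2 in place of CH2Br) | CC(C)(C)[Si](c1ccccc1)(c1ccccc1)OC[C@]1(CC=O)O[C@@H]1CC/C(C)=C\[C@H]2OC(=O)C(C[Cr](Cl)Cl)=C2 | intermediate (not isolated)
20 | (1R,6R,7R,8S,10S)-14-(TBDPS-oxy)-1,10-epoxy-8-hydroxygermacra-4Z,11(13)-dien-12,6-olide (1β,10α-epoxide, trans lactone, 8α-OH) | C=C1C(=O)O[C@@H]2/C=C(/C)CC[C@H]3O[C@]3(CO[Si](c4ccccc4)(c4ccccc4)C(C)(C)C)C[C@H](O)[C@@H]12 | intermediate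
21 | (1R,6R,7R,8R,10S)-14-(TBDPS-oxy)-1,10-epoxy-8-(2-methylpropanoyloxy)germacra-4Z,11(13)-dien-12,6-olide (8β-ester) | C=C1C(=O)O[C@@H]2/C=C(/C)CC[C@H]3O[C@]3(CO[Si](c4ccccc4)(c4ccccc4)C(C)(C)C)C[C@@H](OC(=O)C(C)C)[C@@H]12 | intermediate
22 | CNP0247143.1, (1R,6R,7R,8R,10S)-1,10-epoxy-14-hydroxy-8-(2-methylpropanoyloxy)germacra-4Z,11(13)-dien-12,6-olide | C=C1C(=O)O[C@@H]2/C=C(/C)CC[C@H]3O[C@]3(CO)C[C@@H](OC(=O)C(C)C)[C@@H]12 | target

**Step count and risks**

Total step count: 16. Longest linear sequence: 15 steps (steps 1 and 3 to 16, from neryl acetate); step 2 is a one-step branch.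

Step 14 (key step). What may go wrong: the aldehyde is attacked on its other face, through a chair with the C9 tether pseudo-axial or through a boat, so that facial selectivity at C8 is poor or reversed. Fallback: setting out from 18, the same closure is run and the (1R,6R,7R,8R,10S)-configured C8-epimeric alcohol F1 is separated from 20 and esterified with retention (isobutyric anhydride, DMAP, pyridine, CH2Cl2, 0 °C) instead of with inversion. This comes back to the route at 21, so that both C8 epimers converge.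

Step 15. What may go wrong: the alkoxyphosphonium ion is lost by E2 elimination towards C7 or C9, or the hindered ring carbinol is acylated with retention through an acyloxyphosphonium pathway. Fallback: setting out from 20, chloromethanesulfonyl chloride and pyridine (CH2Cl2, 0 °C) give the C8 chloromethanesulfonate F2, a small and very reactive leaving group. It is displaced with inversion by CsO2CCHMe2 with 18-crown-6 in toluene at 40 °C, which comes back at 21.

Step 11. What may go wrong: the allylic bromide degrades the ruthenium carbene, or closure onto the 1,1-disubstituted acrylate is so slow that ionisation of the doubly allylic ester and oligomerisation take over. Fallback: setting out from 13, acryloyl chloride and iPr2NEt (CH2Cl2, −20 °C) give the acrylate ester F3. Ring-closing metathesis of this unhindered acrylate (second-generation Grubbs catalyst, CH2Cl2, 40 °C) gives the 3-unsubstituted butenolide F4. A Morita–Baylis–Hillman reaction with aqueous formaldehyde (PMe3, THF/H2O, rt) gives the 3-(hydroxymethyl)butenolide F5, and Appel bromination (CBr4, PPh3, CH2Cl2, 0 °C) comes back at 16.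

**Further compounds**

F1 | step 14 | (1R,6R,7R,8R,10S)-14-(TBDPS-oxy)-1,10-epoxy-8-hydroxygermacra-4Z,11(13)-dien-12,6-olide (C8 epimer of 20) | C=C1C(=O)O[C@@H]2/C=C(/C)CC[C@H]3O[C@]3(CO[Si](c4ccccc4)(c4ccccc4)C(C)(C)C)C[C@@H](O)[C@@H]12
F2 | step 15 | C8 chloromethanesulfonate of 20 (configuration of 20 retained) | C=C1C(=O)O[C@@H]2/C=C(/C)CC[C@H]3O[C@]3(CO[Si](c4ccccc4)(c4ccccc4)C(C)(C)C)C[C@H](OS(=O)(=O)CCl)[C@@H]12
F3 | step 11 | acrylate (prop-2-enoate) ester of 13 | CC(C)(C)[Si](c1ccccc1)(c1ccccc1)OC[C@]1(CCO[Si](C)(C)C(C)(C)C)O[C@@H]1CC/C(C)=C\[C@@H](OC(=O)C=C)C=C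
F4 | step 11 | butenolide as 16 but with H in place of the bromomethyl group (C6 arrangement as in 16) | CC(C)(C)[Si](c1ccccc1)(c1ccccc1)OC[C@]1(CCO[Si](C)(C)C(C)(C)C)O[C@@H]1CC/C(C)=C\[C@H]2OC(=O)C=C2
F5 | step 11 | butenolide as 16 but with hydroxymethyl in place of bromomethyl | CC(C)(C)[Si](c1ccccc1)(c1ccccc1)OC[C@]1(CCO[Si](C)(C)C(C)(C)C)O[C@@H]1CC/C(C)=C\[C@H]2OC(=O)C(CO)=C2
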